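## Structural features

The target 21 is a 2,2-dimethylindane, a benzene ring fused through C3a–C7a to a cyclopentane whose C2 carries two methyl groups. Five of the six benzene carbons are substituted: C4 bears an acetoxymethyl arm, C5 a 2-chloroethyl chain and C6 a butanoyloxymethyl arm, and C7 is the only aromatic CH. There is no stereocentre, so every selectivity question concerns position, not configuration. The fragile groups are the two primary benzylic esters (base, hydride, nucleophiles) and the primary 2-arylethyl chloride (E2 loss of HCl to a styrene), and they are best introduced last. The difficulty is twofold: placing three contiguous, different carbon substituents next to the ring fusion without regiochemical ambiguity, and telling apart two arms that differ only in the acyl group on oxygen. The handle for the second problem is steric, since the C4 arm is flanked on both sides (C3a with its C3 methylene, and the C5 chain) and the C6 arm on one side only (C7–H). The feature used for the first problem is hidden symmetry: if the C3–C3a bond is opened and C3 is tied back to C7a, the arene becomes a cyclohexa-2,5-dienyl system with a 3,3-dimethylcyclobutane spiro-fused at C7a, with C5 between two like CH2O arms and a mirror plane through C5 and C7a, and the strain of that cyclobutane drives the forward rearrangement.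

## Logic of the disconnections

21 ⇒ 20 ⇒ 19. The acyl C–O bond at the C4 arm is cut first and the acyl C–O bond at the C6 arm second. Esters are the most labile groups, and removing them leaves one diol with no other oxygen function. The forward demand falls on the step from 19 to 20: the acyl donor must choose the C6 hydroxymethyl (neighbour C7–H) over the doubly flanked C4 hydroxymethyl. After that, 20 has a single hydroxyl left for the conversion to 21.

19 ⇒ 18 ⇒ 17 ⇒ 15. The two O–H bonds of 19 are returned to O–Si bonds (18), the C–Cl bond is exchanged for C–OH (17), and that C–O bond is removed to leave a terminal alkene (15, through 16). The chloride can only be made selectively while both benzylic oxygens are masked. The gain is that three different substituents collapse to a vinyl group between two identical silyloxymethyl arms. Forward, the hydroboration must put oxygen on the terminal carbon, the chlorination must leave the silyl ethers alone, and the desilylation must not eliminate HCl.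

15 ⇒ 14. The C3–C3a bond is cut, C3 is reconnected to C7a, and a hydroxyl is placed on C5. This is the strategic cut: it removes the cyclopentane and the aromaticity together and turns a pentasubstituted benzene into a mirror-symmetric spiro dienol whose only quaternary carbon is the spiro atom. The two ring CH carbons next to the spiro atom are equivalent, so the arene regiochemistry is decided by symmetry, not by directing effects. The forward step must channel the cation from 14 into migration of a cyclobutane ring bond, under acid that spares two silyl ethers and the styrene being formed.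

14 ⇒ 12 + 13. The bond between the carbinol carbon and the vinyl group is cut, revealing a cross-conjugated dienone and a two-carbon nucleophile. It is the only C–C bond at the future C5 that is not in the ring, and cutting it brings the whole C5 chain from a purchased reagent. The forward addition must be 1,2 and must tolerate the two silyloxymethyl groups flanking the carbonyl.

12 ⇒ 11 ⇒ 8 + 9. The two O–Si bonds are cut, then the two bonds between the α-carbons of the dienone and the hydroxymethyl carbons. Both arms then come from one C1 electrophile, two molecules of 9, in a single operation on the symmetric 8, passing through 10. The forward reaction has to run twice, at enone units whose β-carbons sit next to a quaternary centre.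

8 ⇒ 7 ⇒ 3 + 4. Two hydrogens are put back on the saturated side (7). Then the ring C=C bond (aldol bond) and the bond from the spiro carbon to the adjacent ring methylene (Michael bond) are cut. A six-membered ring with a quaternary spiro carbon is reduced to an α-branched aldehyde and a four-carbon enone, with 5 and 6 as the open-chain and ketol stages. Forward, 3 has one enolisable position, so the quaternary centre forms without choice; the dehydrogenation must not expose the strained dienone to strong acid.

3 ⇒ 2 ⇒ 1. No skeletal bond is cut; only C–O and C–H bonds at the exocyclic carbon are adjusted to reach the aldehyde level from the purchased acid. The demands are to stop the oxidation of 2 at 3 and to handle the volatile 3 in solution.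

## Other disconnections considered

Alternative 1: The cut goes through two bonds of the benzene ring, C6–C7 and C3a–C4. The arene is then assembled from a three-carbon ketodiester and a cyclopentanone that already carries C7 as a formyl group.
- **Forward key step:** base would condense the two active methylenes of dimethyl 3-oxopentanedioate A3 with the formyl carbon and the ring carbonyl of 4,4-dimethyl-2-oxocyclopentane-1-carbaldehyde A2. Two dehydrations and enolisation should give the 2-hydroxyisophthalate A1, dimethyl 5-hydroxy-2,2-dimethylindane-4,6-dicarboxylate.
- **In favour:** A2 and A3 are simple, the arene and its full substitution pattern arise in one long-established condensation, and no strained or acid-labile intermediate is involved.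
- **Step economy:** from A1 the sequence triflation, vinyl cross-coupling, hydroboration, chlorination, ester reduction and two acylations would put the whole route near nine steps against thirteen for the chosen plan. On step economy this alternative is the better one.
- **Against:** C5 emerges as a phenol between two esters, so the two-carbon chain must be added by cross-coupling at a doubly ortho-substituted triflate. The chosen plan makes that bond by a simple carbonyl addition before the arene exists. The formylation leading to A2 must choose the correct α-carbon of an unsymmetrical ketone, and condensation at a cyclopentanone carbonyl to give a benzo-fused five-membered ring is the less favourable case of this annulation.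
- **Selectivity:** the two plans are equal in principle, since A1 also presents two like arms that differ only in hindrance. The ester level may even be the better place to use that difference, because a benzoate with two ortho substituents resists saponification strongly.
- **Mechanism:** A1 rests on reversible carbonyl condensations funnelled by aromatisation; the chosen plan rests on an irreversible cationic shift funnelled by strain release and aromatisation. Both are regiochemically unambiguous.

Alternative 2: The cut removes the two exocyclic bonds C6–CH2 and C5–CH2 and closes no ring; the retron is an indane aryne across C5–C6.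
- **Forward key step:** iodine–magnesium exchange with iPrMgCl on the ortho-iodoaryl sulfonate A5 (6-iodo-4-{[(4-methoxybenzyl)oxy]methyl}-2,2-dimethylindan-5-yl 4-chlorobenzenesulfonate) and loss of sulfonate would give the aryne. The silylmethyl Grignard reagent A6 should add at C6, remote from the C4 arm. The C5 arylmagnesium so formed would open oxirane A7 with CuI as catalyst to give the alcohol A4.
- **In favour:** two adjacent C–C bonds are made in one flask. Above all, the arms are differentiated by construction: C4 as a 4-methoxybenzyl ether, C6 as a silylmethyl group that a Tamao–Fleming oxidation would unmask later. No step depends on steric discrimination between two like hydroxyls; on this point the alternative is clearly better than the chosen plan.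
- **Against:** A5 is itself a tetrasubstituted indane. Its synthesis (ring, C4 arm, adjacent iodine and sulfonate) is the real construction problem and is not solved by the key step. The regiochemistry of addition to the aryne rests on a modest bias from one benzylic ether, the arylmagnesium at C5 is flanked on both sides when it must open A7, and A7 is a toxic, flammable gas.
- **Step economy:** the steps after A4 (chlorination, oxidation of the C–Si bond, butanoylation, removal of the benzyl ether, acetylation) are about as many as after 15. With the longer access to A5, no overall gain is expected.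
- **Mechanism:** this is polar organometallic chemistry under kinetic regiocontrol; the chosen plan fixes regiochemistry by symmetry.

Alternative 3: The cut goes through C4–C5 and C3a–C7a, so both rings of the indane are opened at once to the acyclic enediyne ester A9, methyl (9Z)-9-{[(tert-butyldimethylsilyl)oxy]methyl}-12-chloro-5,5-dimethyldodec-9-ene-2,7-diynoate.
- **Forward key step:** heating or acid promotion would make the conjugated enyne of A9 add across the tethered ynoate in an intramolecular dehydro-Diels–Alder reaction. The strained cyclic allene formed must then move hydrogen from C5 to C7 to give the arene A8.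
- **In favour:** this is the most convergent plan. Cyclopentane and benzene form in one step, the gem-dimethyl tether should help closure (Thorpe–Ingold effect), and the chloroethyl chain is carried from the start. The arms are born different (methyl ester at C4, silyl ether at C6), which is better than the chosen plan. The steps after the key step (ester reduction, acetylation, desilylation, butanoylation) are equal or fewer.
- **Against:** A9 needs a trisubstituted alkenyl unit of defined geometry and selective elaboration of both ends of a diyne, probably as many steps as the way to 14. Cycloaddition of an unactivated enyne normally needs high temperature, at which the alkyl chloride and silyl ether may suffer. The hydrogen shift that turns the cyclic allene into the arene is not an allowed concerted suprafacial process, so it relies on proton-transfer or radical pathways that can also lead to by-products.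
- **Comparison:** the chosen plan runs its key step at or below room temperature through a cation with one productive exit, but pays later with the differentiation of the arms.

Key step: step 8

Remark on the chemistry: indane locants (C1 to C7a) are used for 15 to 21 and spiro[3.5]nonane locants (cyclobutane C1 to C3, spiro atom C4, six-membered ring C5 to C9) for 6 to 14. Compounds 14 and 15 map atom for atom onto 21. The carbinol of 14 is allylic three times over (two ring alkenes and the vinyl group), so its cation is also delocalised onto the vinyl terminus. The precursor therefore carries the acid-stable tert-butyldiphenylsilyl ethers, is quenched at neutral pH, is used crude, and is rearranged with only catalytic acid at low temperature.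

Step 1
Reactants: 1 3,3-dimethylcyclobutane-1-carboxylic acid
Product: 2 (3,3-dimethylcyclobutyl)methanol
Conditions: LiAlH4, THF, 0 °C to reflux; then H2O, aq. NaOH
Reagents that add atoms: none
Why: Hydride reduction of a carboxylic acid to the primary alcohol; the cyclobutane and the gem-dimethyl group are inert to LiAlH4 and no stereocentre is involved.

Step 2
Reactants: 2 (3,3-dimethylcyclobutyl)methanol
Product: 3 3,3-dimethylcyclobutane-1-carbaldehyde
Conditions: TEMPO (cat.), KBr (cat.), NaOCl, NaHCO3, toluene/H2O, 0 °C; dried toluene solution used directly
Reagents that add atoms: none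
Why: TEMPO/hypochlorite (oxoammonium) oxidation of a primary alcohol should halt at the aldehyde under buffered two-phase conditions; running it in toluene lets the volatile 3 go on as a solution.

Step 3
Reactants: 3 3,3-dimethylcyclobutane-1-carbaldehyde; 4 but-3-en-2-one
Product: 7 2,2-dimethylspiro[3.5]non-5-en-7-one, via keto aldehyde 5 (not isolated), via ketol 6 (not isolated)
Conditions: H2SO4 (cat.), toluene, 45 °C then reflux (Dean–Stark)
Reagents that add atoms: none
Why: Acid-catalysed Robinson annulation: the enol of the α-branched aldehyde adds to 4 (Michael addition, giving 5), the methyl ketone closes onto the neopentyl aldehyde (aldol, giving 6) and water is lost to the enone. Compound 3 has one enolisable position only, so the quaternary spiro carbon forms without regiochemical choice.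

Step 4
Reactants: 7 2,2-dimethylspiro[3.5]non-5-en-7-one
Product: 8 2,2-dimethylspiro[3.5]nona-5,8-dien-7-one
Conditions: IBX, DMSO/toluene, 70 °C
Reagents that add atoms: none
Why: IBX-mediated α,β-dehydrogenation of a ketone via its enol introduces the second ring alkene at the only CH2–CH2 pair; the quaternary spiro carbon prevents tautomerisation to a phenol, and the nearly neutral medium should avoid acid-triggered ring expansion of the strained dienone.

Step 5
Reactants: 8 2,2-dimethylspiro[3.5]nona-5,8-dien-7-one; 9 formaldehyde (two molecules are incorporated, one per enone flank)
Product: 11 6,8-bis(hydroxymethyl)-2,2-dimethylspiro[3.5]nona-5,8-dien-7-one, via mono-adduct 10 (not isolated)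
Conditions: 37% aq. HCHO (5 equiv), DMAP (0.3 equiv), THF/H2O, rt to 40 °C
Reagents that add atoms: formaldehyde (the second equivalent of 9, which supplies the second CH2OH arm), C=O
Why: Twofold Morita–Baylis–Hillman hydroxymethylation: DMAP adds to a β-carbon, the enolate captures one molecule of 9 and loss of DMAP restores the enone, first on one flank (10) and then, with a second molecule of 9, on the other. The two enone halves are equivalent and independent, and there is no γ-hydrogen through which the adducts could isomerise.

Step 6
Reactants: 11 6,8-bis(hydroxymethyl)-2,2-dimethylspiro[3.5]nona-5,8-dien-7-one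
Product: 12 6,8-bis({[tert-butyl(diphenyl)silyl]oxy}methyl)-2,2-dimethylspiro[3.5]nona-5,8-dien-7-one
Conditions: TBDPSCl (2.4 equiv), imidazole, DMF, 0 °C to rt
Reagents that add atoms: tert-butyl(chloro)diphenylsilane (TBDPSCl, two equivalents incorporated), CC(C)(C)[Si](Cl)(c1ccccc1)c1ccccc1
Why: Imidazole-mediated silylation of two primary allylic alcohols; the tert-butyldiphenylsilyl ether is chosen because it withstands the Grignard reagent, catalytic sulfonic acid, alkaline peroxide and the chlorination that follow.

Step 7
Reactants: 12 6,8-bis({[tert-butyl(diphenyl)silyl]oxy}methyl)-2,2-dimethylspiro[3.5]nona-5,8-dien-7-one; 13 vinylmagnesium bromide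
Product: 14 6,8-bis({[tert-butyl(diphenyl)silyl]oxy}methyl)-7-ethenyl-2,2-dimethylspiro[3.5]nona-5,8-dien-7-ol
Conditions: CH2=CHMgBr, THF, −78 to −20 °C; pH 7 phosphate buffer; crude product used at once
Reagents that add atoms: none
Why: Grignard 1,2-addition to a ketone without α-hydrogens (no enolisation); conjugate addition is disfavoured because both β-carbons are bonded to the quaternary spiro carbon. The carbinol carbon is not stereogenic because its two ring branches are identical, and the neutral quench should keep the acid-labile dienol intact.

Step 8
Reactants: 14 6,8-bis({[tert-butyl(diphenyl)silyl]oxy}methyl)-7-ethenyl-2,2-dimethylspiro[3.5]nona-5,8-dien-7-ol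
Product: 15 4,6-bis({[tert-butyl(diphenyl)silyl]oxy}methyl)-5-ethenyl-2,2-dimethylindane
Conditions: TsOH·H2O (5 mol %), CH2Cl2, −20 to 0 °C; Et3N quench
Reagents that add atoms: none
Why: Protonation and loss of water from the tertiary carbinol, which is allylic three times over, gives a delocalised cation with charge at the carbinol carbon, at the two ring CH carbons next to the spiro centre and at the vinyl terminus. From the form with charge beside the spiro carbon, a cyclobutane C–C bond undergoes a suprafacial 1,2-shift (Wagner–Meerwein) to that carbon, so the cyclopentane is closed by ring expansion of the four-membered ring and not by an end-to-end cyclisation, and the C3–C3a bond of the indane is formed. The resulting arenium ion loses the proton from C3a and becomes the benzene ring. This is the dienol–benzene rearrangement of 4,4-disubstituted cyclohexa-2,5-dienols in its ring-expanding spirocyclic form, the counterpart of the dienone–phenol rearrangement of spiro dienones. No stereocentre is created. The step needs migration to win over capture of the cation (by water, sulfonate or a silyl ether oxygen at the vinyl terminus) and over acid damage to the product; capture is reversible, whereas the shift releases cyclobutane strain and ends in aromatisation, and low temperature with only catalytic acid protects the styrene and the silyl ethers. Regiochemistry is not an issue because 14 has a mirror plane through the carbinol and spiro carbons, so a shift to either flank gives the same 15.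

Step 9
Reactants: 15 4,6-bis({[tert-butyl(diphenyl)silyl]oxy}methyl)-5-ethenyl-2,2-dimethylindane
Product: 17 2-[4,6-bis({[tert-butyl(diphenyl)silyl]oxy}methyl)-2,2-dimethylindan-5-yl]ethan-1-ol, via alkylborane 16 (not isolated)
Conditions: 9-BBN, THF, rt to 50 °C; then aq. NaOH, 30% H2O2, 0 °C to rt
Reagents that add atoms: 9-borabicyclo[3.3.1]nonane, B1C2CCCC1CCC2 (boron and ring carbons in 16 only); hydrogen peroxide, OO (oxygen of 17)
Why: Hydroboration–oxidation: 9-BBN places boron on the terminal carbon of the aryl alkene (anti-Markovnikov, steric and electronic control) and alkaline peroxide replaces boron by hydroxyl with retention; the silyl ethers are stable to both stages.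

Step 10
Reactants: 17 2-[4,6-bis({[tert-butyl(diphenyl)silyl]oxy}methyl)-2,2-dimethylindan-5-yl]ethan-1-ol
Product: 18 4,6-bis({[tert-butyl(diphenyl)silyl]oxy}methyl)-5-(2-chloroethyl)-2,2-dimethylindane
Conditions: PPh3, N-chlorosuccinimide, THF, 0 °C to rt
Reagents that add atoms: N-chlorosuccinimide, O=C1CCC(=O)N1Cl
Why: Appel-type chlorination: the chlorophosphonium ion from PPh3 and N-chlorosuccinimide activates the primary alcohol and chloride displaces Ph3P=O by SN2; the neutral conditions leave the benzylic silyl ethers untouched and avoid CCl4.

Step 11
Reactants: 18 4,6-bis({[tert-butyl(diphenyl)silyl]oxy}methyl)-5-(2-chloroethyl)-2,2-dimethylindane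
Product: 19 [5-(2-chloroethyl)-2,2-dimethylindane-4,6-diyl]dimethanol
Conditions: TBAF, AcOH, THF, rt
Reagents that add atoms: none
Why: Fluoride-driven cleavage of both silyl ethers (strong Si–F bond); buffering with acetic acid lowers the basicity of fluoride so that the 2-arylethyl chloride should not undergo E2 elimination.

Step 12
Reactants: 19 [5-(2-chloroethyl)-2,2-dimethylindane-4,6-diyl]dimethanol
Product: 20 [5-(2-chloroethyl)-4-(hydroxymethyl)-2,2-dimethylindan-6-yl]methyl butanoate
Conditions: immobilised Candida antarctica lipase B, vinyl butanoate, MTBE, 30 °C
Reagents that add atoms: vinyl butanoate, CCCC(=O)OC=C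
Why: Lipase-catalysed irreversible transesterification with a vinyl ester (the enol released tautomerises to acetaldehyde); the acyl-enzyme should accept the C6 hydroxymethyl, which has an unsubstituted ortho position (C7–H), far more readily than the C4 hydroxymethyl, which is flanked by the chloroethyl chain and the C3 methylene. The reaction is stopped at the monoester.

Step 13
Reactants: 20 [5-(2-chloroethyl)-4-(hydroxymethyl)-2,2-dimethylindan-6-yl]methyl butanoate
Product: 21 [4-(acetoxymethyl)-5-(2-chloroethyl)-2,2-dimethylindan-6-yl]methyl butanoate
Conditions: Ac2O, pyridine, DMAP (cat.), CH2Cl2, 0 °C to rt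
Reagents that add atoms: acetic anhydride, CC(=O)OC(C)=O
Why: DMAP-catalysed acetylation (via the N-acetylpyridinium ion) of the one remaining, more hindered primary alcohol; the butanoate at C6 is too remote to migrate and the alkyl chloride is inert to pyridine at room temperature.

## Compound list

1 | 3,3-dimethylcyclobutane-1-carboxylic acid | CC1(C)CC(C(=O)O)C1 | starting material
2 | (3,3-dimethylcyclobutyl)methanol | CC1(C)CC(CO)C1 | intermediate
3 | 3,3-dimethylcyclobutane-1-carbaldehyde | CC1(C)CC(C=O)C1 | intermediate
4 | but-3-en-2-one | CC(=O)C=C | starting material
5 | 3,3-dimethyl-1-(3-oxobutyl)cyclobutane-1-carbaldehyde | CC(=O)CCC1(C=O)CC(C)(C)C1 | intermediate (not isolated)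
6 | 5-hydroxy-2,2-dimethylspiro[3.5]nonan-7-one (racemic at C5) | CC1(C)CC2(C1)C(O)CC(=O)CC2 | intermediate (not isolated)
7 | 2,2-dimethylspiro[3.5]non-5-en-7-one | CC1(C)CC2(C1)C=CC(=O)CC2 | intermediate
8 | 2,2-dimethylspiro[3.5]nona-5,8-dien-7-one | CC1(C)CC2(C1)C=CC(=O)C=C2 | intermediate
9 | formaldehyde | C=O | starting material
10 | 6-(hydroxymethyl)-2,2-dimethylspiro[3.5]nona-5,8-dien-7-one | CC1(C)CC2(C1)C=CC(=O)C(CO)=C2 | intermediate (not isolated)
11 | 6,8-bis(hydroxymethyl)-2,2-dimethylspiro[3.5]nona-5,8-dien-7-one | CC1(C)CC2(C1)C=C(CO)C(=O)C(CO)=C2 | intermediate
12 | 6,8-bis({[tert-butyl(diphenyl)silyl]oxy}methyl)-2,2-dimethylspiro[3.5]nona-5,8-dien-7-one | CC1(C)CC2(C1)C=C(CO[Si](c1ccccc1)(c1ccccc1)C(C)(C)C)C(=O)C(CO[Si](c1ccccc1)(c1ccccc1)C(C)(C)C)=C2 | intermediate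
13 | vinylmagnesium bromide | C=C[Mg]Br | starting material
14 | 6,8-bis({[tert-butyl(diphenyl)silyl]oxy}methyl)-7-ethenyl-2,2-dimethylspiro[3.5]nona-5,8-dien-7-ol | CC1(C)CC2(C1)C=C(CO[Si](c1ccccc1)(c1ccccc1)C(C)(C)C)C(O)(C=C)C(CO[Si](c1ccccc1)(c1ccccc1)C(C)(C)C)=C2 | intermediate
15 | 4,6-bis({[tert-butyl(diphenyl)silyl]oxy}methyl)-5-ethenyl-2,2-dimethylindane | CC1(C)Cc2cc(CO[Si](c3ccccc3)(c3ccccc3)C(C)(C)C)c(C=C)c(CO[Si](c3ccccc3)(c3ccccc3)C(C)(C)C)c2C1 | intermediate
16 | 9-{2-[4,6-bis({[tert-butyl(diphenyl)silyl]oxy}methyl)-2,2-dimethylindan-5-yl]ethyl}-9-borabicyclo[3.3.1]nonane | CC1(C)Cc2cc(CO[Si](c3ccccc3)(c3ccccc3)C(C)(C)C)c(CCB3C4CCCC3CCC4)c(CO[Si](c3ccccc3)(c3ccccc3)C(C)(C)C)c2C1 | intermediate (not isolated)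
17 | 2-[4,6-bis({[tert-butyl(diphenyl)silyl]oxy}methyl)-2,2-dimethylindan-5-yl]ethan-1-ol | CC1(C)Cc2cc(CO[Si](c3ccccc3)(c3ccccc3)C(C)(C)C)c(CCO)c(CO[Si](c3ccccc3)(c3ccccc3)C(C)(C)C)c2C1 | intermediate
18 | 4,6-bis({[tert-butyl(diphenyl)silyl]oxy}methyl)-5-(2-chloroethyl)-2,2-dimethylindane | CC1(C)Cc2cc(CO[Si](c3ccccc3)(c3ccccc3)C(C)(C)C)c(CCCl)c(CO[Si](c3ccccc3)(c3ccccc3)C(C)(C)C)c2C1 | intermediate
19 | [5-(2-chloroethyl)-2,2-dimethylindane-4,6-diyl]dimethanol | CC1(C)Cc2cc(CO)c(CCCl)c(CO)c2C1 | intermediate
20 | [5-(2-chloroethyl)-4-(hydroxymethyl)-2,2-dimethylindan-6-yl]methyl butanoate | CCCC(=O)OCc1cc2c(c(CO)c1CCCl)CC(C)(C)C2 | intermediate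
21 | [4-(acetoxymethyl)-5-(2-chloroethyl)-2,2-dimethylindan-6-yl]methyl butanoate | CCCC(=O)OCc1cc2c(c(COC(C)=O)c1CCCl)CC(C)(C)C2 | target

## Step count and least certain steps

Total: 13 steps. Longest linear sequence: 13 steps (from 1; compounds 4, 9 and 13 are purchased).

Step 8 (key step). The most likely failure is diversion of the delocalised cation: capture at the vinyl terminus by a neighbouring silyl ether oxygen with loss of the silyl group, or acid-induced cationic oligomerisation or cyclisation of the styrene once it has formed. Fallback: set out from 12 and run the ring expansion at the ketone level, where no vinyl group is present. CF3CO2H in CH2Cl2 at 0 °C should bring about the dienone–phenol rearrangement with the same cyclobutane-to-cyclopentane shift and give 4,6-bis({[tert-butyl(diphenyl)silyl]oxy}methyl)-2,2-dimethylindan-5-ol F1. Triflic anhydride and pyridine would convert it into 4,6-bis({[tert-butyl(diphenyl)silyl]oxy}methyl)-2,2-dimethylindan-5-yl trifluoromethanesulfonate F2. Suzuki–Miyaura coupling of F2 with potassium vinyltrifluoroborate (Pd(OAc)2, SPhos, K2CO3, THF/H2O, 70 °C) would return to the route at 15.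

Step 5. The most likely failure is stalling: conjugate addition of the amine catalyst to β-carbons that are bonded to the quaternary spiro centre is slow, so the reaction may stop after one arm or be overtaken by hemiacetal and ether formation with excess formaldehyde. Fallback: set out from 8 and iodinate both α-positions with I2 and pyridine in CH2Cl2 to give 6,8-diiodo-2,2-dimethylspiro[3.5]nona-5,8-dien-7-one F3. Twofold Stille coupling of F3 with (tributylstannyl)methanol (Pd(PPh3)4, CuI, dioxane, 80 °C) would return to the route at 11.

Step 12. The most likely failure is insufficient discrimination between the two primary benzylic hydroxyls, giving acylation at C4 or at both arms, or slow turnover because even the C6 arm has one ortho substituent. Fallback: set out from 19 and use a much bulkier electrophile for the discriminating event. One equivalent of TBDPSCl with imidazole in CH2Cl2 at −40 °C should silylate the C6 arm to give [6-({[tert-butyl(diphenyl)silyl]oxy}methyl)-5-(2-chloroethyl)-2,2-dimethylindan-4-yl]methanol F4. Acetylation (Ac2O, pyridine, DMAP) would give [6-({[tert-butyl(diphenyl)silyl]oxy}methyl)-5-(2-chloroethyl)-2,2-dimethylindan-4-yl]methyl acetate F5. Buffered desilylation (TBAF, AcOH, THF) would give [5-(2-chloroethyl)-6-(hydroxymethyl)-2,2-dimethylindan-4-yl]methyl acetate F6. Butanoylation of F6 with butanoic anhydride, pyridine and DMAP would return to the route at 21.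

Step 4. The most likely failure is incomplete dehydrogenation, or premature acid-promoted ring expansion of the strained dienone at the elevated temperature. Fallback: set out from 7 and form the cross-conjugated silyl dienol ether with LiN(iPr)2 and Me3SiCl in THF at −78 °C, [(2,2-dimethylspiro[3.5]nona-5,7-dien-7-yl)oxy]trimethylsilane F7. Saegusa–Ito oxidation with Pd(OAc)2 in MeCN at room temperature would return to the route at 8.

Step 7. The most likely failure is slow addition to a carbonyl flanked by two substituted alkenes, or conjugate addition followed by expulsion of silyloxide. Fallback: set out from 12 and add the smaller ethynylmagnesium bromide (THF, 0 °C), which should attack only the carbonyl carbon, to give 6,8-bis({[tert-butyl(diphenyl)silyl]oxy}methyl)-7-ethynyl-2,2-dimethylspiro[3.5]nona-5,8-dien-7-ol F8. Semi-hydrogenation of the alkyne (H2, Pd/CaCO3 poisoned with Pb(OAc)2, quinoline, EtOAc) would return to the route at 14.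

## Further compounds

F1 | step 8 | 4,6-bis({[tert-butyl(diphenyl)silyl]oxy}methyl)-2,2-dimethylindan-5-ol | CC1(C)Cc2cc(CO[Si](c3ccccc3)(c3ccccc3)C(C)(C)C)c(O)c(CO[Si](c3ccccc3)(c3ccccc3)C(C)(C)C)c2C1
F2 | step 8 | 4,6-bis({[tert-butyl(diphenyl)silyl]oxy}methyl)-2,2-dimethylindan-5-yl trifluoromethanesulfonate | CC1(C)Cc2cc(CO[Si](c3ccccc3)(c3ccccc3)C(C)(C)C)c(OS(=O)(=O)C(F)(F)F)c(CO[Si](c3ccccc3)(c3ccccc3)C(C)(C)C)c2C1
F3 | step 5 | 6,8-diiodo-2,2-dimethylspiro[3.5]nona-5,8-dien-7-one | CC1(C)CC2(C1)C=C(I)C(=O)C(I)=C2
F4 | step 12 | [6-({[tert-butyl(diphenyl)silyl]oxy}methyl)-5-(2-chloroethyl)-2,2-dimethylindan-4-yl]methanol | CC1(C)Cc2cc(CO[Si](c3ccccc3)(c3ccccc3)C(C)(C)C)c(CCCl)c(CO)c2C1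
F5 | step 12 | [6-({[tert-butyl(diphenyl)silyl]oxy}methyl)-5-(2-chloroethyl)-2,2-dimethylindan-4-yl]methyl acetate | CC1(C)Cc2cc(CO[Si](c3ccccc3)(c3ccccc3)C(C)(C)C)c(CCCl)c(COC(C)=O)c2C1
F6 | step 12 | [5-(2-chloroethyl)-6-(hydroxymethyl)-2,2-dimethylindan-4-yl]methyl acetate | CC1(C)Cc2cc(CO)c(CCCl)c(COC(C)=O)c2C1
F7 | step 4 | [(2,2-dimethylspiro[3.5]nona-5,7-dien-7-yl)oxy]trimethylsilane | CC1(C)CC2(C1)C=CC(O[Si](C)(C)C)=CC2
F8 | step 7 | 6,8-bis({[tert-butyl(diphenyl)silyl]oxy}methyl)-7-ethynyl-2,2-dimethylspiro[3.5]nona-5,8-dien-7-ol | CC1(C)CC2(C1)C=C(CO[Si](c1ccccc1)(c1ccccc1)C(C)(C)C)C(O)(C#C)C(CO[Si](c1ccccc1)(c1ccccc1)C(C)(C)C)=C2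
A1 | alternative 1 | dimethyl 5-hydroxy-2,2-dimethylindane-4,6-dicarboxylate | COC(=O)c1cc2c(c(C(=O)OC)c1O)CC(C)(C)C2
A2 | alternative 1 | 4,4-dimethyl-2-oxocyclopentane-1-carbaldehyde (racemic, largely enolised) | CC1(C)CC(C=O)C(=O)C1
A3 | alternative 1 | dimethyl 3-oxopentanedioate | COC(=O)CC(=O)CC(=O)OC
A4 | alternative 2 | 2-[6-{[dimethyl(propan-2-yloxy)silyl]methyl}-4-{[(4-methoxybenzyl)oxy]methyl}-2,2-dimethylindan-5-yl]ethan-1-ol | CC1(C)Cc2cc(C[Si](C)(C)OC(C)C)c(CCO)c(COCc3ccc(OC)cc3)c2C1
A5 | alternative 2 | 6-iodo-4-{[(4-methoxybenzyl)oxy]methyl}-2,2-dimethylindan-5-yl 4-chlorobenzenesulfonate | CC1(C)Cc2cc(I)c(OS(=O)(=O)c3ccc(Cl)cc3)c(COCc3ccc(OC)cc3)c2C1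
A6 | alternative 2 | {[dimethyl(propan-2-yloxy)silyl]methyl}magnesium chloride | CC(C)O[Si](C)(C)C[Mg]Cl
A7 | alternative 2 | oxirane | C1CO1
A8 | alternative 3 | methyl 6-{[(tert-butyldimethylsilyl)oxy]methyl}-5-(2-chloroethyl)-2,2-dimethylindane-4-carboxylate | COC(=O)c1c(CCCl)c(CO[Si](C)(C)C(C)(C)C)cc2c1CC(C)(C)C2
A9 | alternative 3 | methyl (9Z)-9-{[(tert-butyldimethylsilyl)oxy]methyl}-12-chloro-5,5-dimethyldodec-9-ene-2,7-diynoate | COC(=O)C#CCC(C)(C)CC#C/C(CO[Si](C)(C)C(C)(C)C)=C/CCCl
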